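Remarks on the chemistry (assumptions):
- The target has no stereogenic centre and no axial descriptor. The two aryl–indolyl axes are taken to rotate freely, so no stereocontrol is planned.
- (1-Tosylindol-3-yl)boronic acid 5 is assumed to be a catalogue compound, like 1, 8 and the reagents.
- The structures of 7, 11, 12 and 13 were checked atom by atom against 14 (7 + 11 − H2O − NH3 = 13; 13 − C7H6O2S = 14); no structural correction is needed.

## Structural features

The target 14 is a hexasubstituted benzene (central ring) with methoxy groups on C2, C3, C5 and C6 and two indol-3-yl groups on C1 and C4, para to each other. Indole A (on C1) carries a 3-methylbut-2-enyl (prenyl) chain on C5, whereas indole B (on C4) is unsubstituted; both have free N–H and free C2–H. There is no stereocentre, so no question of neighbouring stereocentres arises; each aryl–indolyl axis is flanked by two methoxy groups but is expected to rotate. The fragile groups are the trisubstituted prenyl alkene (strong protic acid, electrophilic halogen, nitrosating agents, osmylation, hydrogenation), the two indoles (acid-promoted oligomerisation, oxidation) and the tetraalkoxybenzene, which is easily oxidised to a quinone. The real difficulty is that the molecule is a desymmetrised version of a symmetric core: two nearly identical indoles must be attached through hindered bonds to equivalent para positions, and only one of them may carry a prenyl group, at C5, a position that direct substitution of an indole does not reach. The key step exploits the fact that in indole A the N1–C2 and C3–C3a bonds are those made by a Fischer indolization. C5 lies para to the N-bearing carbon C7a, so a 4-substituted arylhydrazine maps onto it without ambiguity. C3, which bears the central ring, is the α-carbon of an arylacetaldehyde and C2 is its carbonyl carbon.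

## Logic of the disconnections

14 ⇒ 13. The N–S bond of the sulfonamide on indole B is cut. Indole B has to be masked while indole A is formed in acid in the presence of an aldehyde, and an N-sulfonyl group is the mask that survives cross-coupling, oxidation and acetic acid. Nothing is gained in skeleton, but the last step becomes a single base-mediated deprotection. The demand is that the base removes the sulfonyl group without touching the methyl ethers, the free indole A or the alkene.

13 ⇒ 7 + 11 (through 12). The C3–C3a and N1–C2 bonds of indole A are cut. This separates the only substituted indole into a simple para-substituted hydrazine and a two-ring aldehyde, and it removes the C5-regiochemistry problem. The forward step needs an acid strong enough to drive ene-hydrazine formation and rearrangement but too weak to protonate the prenyl alkene. The aldehyde must also be fully tied up as 12 before heating.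

7 ⇒ 6. No skeletal bond is cut; the aldehyde is traced back to a primary alcohol. The arylacetaldehyde is the least storable compound of the route, so it is unveiled one step before use under neutral, non-aqueous conditions; this avoids an osmium-mediated alkene cleavage next to an indole. The demand is an oxidant that stops at the aldehyde and ignores the electron-rich rings.

6 ⇒ 4 + 5. The biaryl bond between C4 of the central ring and C3 of indole B is cut. Indole B is unsubstituted and available ready-made as its N-sulfonyl boronic acid, so the problem shrinks to a single monocyclic aryl bromide. The forward coupling must insert palladium into a hindered, electron-rich C–Br bond faster than the heteroaryl boronic acid is protodeboronated.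

4 ⇒ 2 (through 3). The bond between C1 of the central ring and the side-chain CH2 is cut; the two carbons come from a C2 epoxide. Exchange of exactly one of the two equivalent bromines is the desymmetrising event of the whole synthesis. It requires one equivalent of alkyllithium at low temperature and a clean SN2 opening by a hindered aryllithium.

2 ⇒ 1. The two C–Br bonds are cut. Only two ring positions are free and both are activated, so the regiochemistry is automatic. The halogenation must not oxidise the tetraalkoxybenzene.

11 ⇒ 10. The aryl C–N bond is cut. Forming the hydrazine by palladium-catalysed coupling under basic conditions avoids a diazotisation–reduction sequence, in which the prenyl alkene would meet nitrosating agents and mineral acid. The demand is monoarylation of the unsubstituted N–N nucleophile.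

10 ⇒ 8 (through 9). The aryl–CH2 bond of the prenyl group is cut. One bromine of a symmetric dihalide is converted into the nucleophile and the other is kept for the C–N coupling. The allylic substitution must occur at the primary (α) carbon of the prenyl electrophile.

## Other disconnections considered

Alternative 1: The cut is through the C1–C2 and C3–C4 bonds of the central ring. The ring is built from a four-carbon chain that already carries both indoles (C4–C5–C6–C1) and a two-carbon oxalyl unit (C2–C3). In the forward key step the bis-enolate of 1-(1-SEM-indol-3-yl)-4-(5-prenyl-1-SEM-indol-3-yl)butane-2,3-dione A2 would be C-acylated twice by an oxalic diester, the second time in a Dieckmann-like 6-exo-trig closure. The resulting tetraone would enolise to 2,5-dihydroxy-3-(1-SEM-indol-3-yl)-6-(5-prenyl-1-SEM-indol-3-yl)-1,4-benzoquinone A1.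
- In its favour: the central ring is made with all six substituents in place, so neither hindered biaryl coupling is needed, and on this point it is better than the chosen plan. The para relation of the indoles is built into the chain, no transition metal is used, and the natural quinone oxidation level is reached directly.
- Against it: A2, an α-diketone flanked by two different indolylmethyl groups, is harder to make than any intermediate of the chosen route. It needs an unsymmetrical union of two indolylacetyl units and a separately built indole that already carries the C5 prenyl group, so the regiochemical problem is only moved. The bis-enolate can also O-acylate or close a five-membered ring by aldol attack on its own ketone. A1 is at the wrong oxidation and alkylation state for 14: reduction to the hydroquinone, four O-methylations and two SEM removals would follow.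
- Comparison: on structure, both plans fix the unsymmetry before ring formation, but here it resides in a fragile acyclic diketone and in the chosen plan in an aryl bromide made by monolithiation. On mechanism, enolate acylation under strong base and an acid-mediated sigmatropic rearrangement are equally established reaction classes, but more competing pathways are open here. On step economy the alternative is longer, with at least three operations after its key step against one.

Alternative 2: The cut is through C1–C2 and C4–C5, dividing the central ring into two three-carbon halves, each an indolylpyruvate unit. In the forward key step, soft enolisation (MgBr2·OEt2 and a tertiary amine) of a mixture of S-ethyl 3-(indol-3-yl)-2-oxopropanethioate A4 and S-ethyl 3-(5-prenylindol-3-yl)-2-oxopropanethioate A5 would let each methylene attack the thioester carbonyl of the other. An intermolecular Claisen condensation followed by a 6-exo-trig one would give 2,5-dihydroxy-3-(indol-3-yl)-6-(5-prenylindol-3-yl)-1,4-benzoquinone A3.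
- In its favour: it is the shortest and most convergent plan on paper, needs no N-protection and follows the presumed biogenesis. In step count and protecting-group economy it is better than the chosen plan.
- Against it: A4 and A5 differ only by a remote prenyl group, so nothing distinguishes cross- from self-condensation. A statistical mixture of A3 and the two symmetrical quinones must be expected; at most half of the material can become A3, and the three products differ only in their prenyl content. Indolylpyruvate derivatives are largely enolic, air-sensitive and prone to self-condensation. The prenylated half again needs a separately built C5-prenylated indole, and reductive tetra-O-methylation beside two free N–H groups is still required.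
- Comparison: on structure, this plan does not encode the unsymmetry at all, whereas the chosen plan does so by desymmetrising 2. On mechanism it is equal to alternative 1 (Claisen chemistry), but milder. On step economy it wins only if the statistical step and the separation are accepted.

Alternative 3: The cut is through the N1–C7a and C3–C3a bonds of indole B. Its benzo ring comes from an aryne and its N1–C2–C3 unit from a 2H-azirine on the central ring. In the forward key step, fluoride would release the aryne from 2-(trimethylsilyl)phenyl trifluoromethanesulfonate A8. The nitrogen of 3-[2,3,5,6-tetramethoxy-4-(5-prenyl-1-SEM-indol-3-yl)phenyl]-2H-azirine A7 would add to it, the aryl anion would close on the C=N carbon, and opening of the strained N1–C3 bond and tautomerisation would give 3-[4-(indol-3-yl)-2,3,5,6-tetramethoxyphenyl]-5-prenyl-1-SEM-indole A6.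
- In its favour: the conditions are neutral and acid-free, which is better for the prenyl group than the chosen plan as far as acidity goes. The free N–H of indole B is formed directly, the aryne is symmetrical so no regiochemistry arises, and two bonds and one ring are made in one step, equal to the Fischer step in bond economy.
- Against it: the method is spent on the indole that needs no construction, since unsubstituted indole B can be bought as 5. Indole A with its C5 prenyl group must still be made by other means and carried, SEM-protected, through the azirine synthesis. A7 needs several steps on a hindered, electron-rich ring (vinyl azide thermolysis or Neber-type closure), some with energetic intermediates. Arynes are unselective electrophiles that can undergo an ene reaction with the prenyl alkene, N-arylate the new N–H or attack indole A. A SEM removal follows.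
- Comparison: on structure, the chosen plan puts ring construction where the substitution pattern is the problem; this plan puts it where there is none. On mechanism, polar addition with strain release and a [3,3] shift are both credible, but the chemoselectivity demands are higher here. On step economy this plan is longer.

Key step: step 7

## Route

Step 1
Reactants: 1 1,2,4,5-tetramethoxybenzene
Product: 2 1,4-dibromo-2,3,5,6-tetramethoxybenzene
Conditions: Br2 (2.1 equiv), CH2Cl2, 0 °C → rt, dark
Reagents that add atoms: bromine, BrBr
Why: Electrophilic aromatic bromination; the only two C–H positions are each flanked by two methoxy groups and strongly activated, so the para-dibromide is the sole substitution product, and the anhydrous non-nucleophilic medium should disfavour oxidative demethylation to a quinone.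

Step 2
Reactants: 2 1,4-dibromo-2,3,5,6-tetramethoxybenzene
Product: 4 2-(4-bromo-2,3,5,6-tetramethoxyphenyl)ethanol, via aryllithium 3 (not isolated)
Conditions: n-BuLi (1.05 equiv), THF, −78 °C; ethylene oxide (3 equiv, THF solution), −78 °C → rt; H2O
Reagents that add atoms: ethylene oxide (oxirane), C1CO1
Why: Lithium–bromine exchange with one equivalent of n-BuLi should stop at the mono-lithio species 3 (a second exchange on an aryl anion is far slower; 3 is stabilised by the two flanking methoxy groups), and SN2 opening of the epoxide by 3 installs the two-carbon chain at the alcohol oxidation level.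

Step 3
Reactants: 4 2-(4-bromo-2,3,5,6-tetramethoxyphenyl)ethanol; 5 (1-tosylindol-3-yl)boronic acid
Product: 6 2-[2,3,5,6-tetramethoxy-4-(1-tosylindol-3-yl)phenyl]ethanol
Conditions: 5 (1.6 equiv), Pd(OAc)2 (5 mol %), SPhos (2-dicyclohexylphosphino-2',6'-dimethoxybiphenyl, 10 mol %), K3PO4 (3 equiv), toluene/H2O (10:1), 90 °C, Ar
Reagents that add atoms: none
Why: Suzuki–Miyaura coupling; the bulky, electron-rich biarylphosphine lets zerovalent palladium insert into the di-ortho-substituted, electron-rich C–Br bond and tolerates the free alcohol, while the N-sulfonyl group slows protodeboronation of the indol-3-yl boron species and survives phosphate base.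

Step 4
Reactants: 6 2-[2,3,5,6-tetramethoxy-4-(1-tosylindol-3-yl)phenyl]ethanol
Product: 7 2-[2,3,5,6-tetramethoxy-4-(1-tosylindol-3-yl)phenyl]acetaldehyde
Conditions: Dess–Martin periodinane (1.3 equiv), CH2Cl2, 0 °C → rt; Na2S2O3/NaHCO3 wash; used the same day
Reagents that add atoms: none
Why: Dess–Martin oxidation of a primary alcohol; under anhydrous, nearly neutral conditions no aldehyde hydrate forms, so the oxidation should stop at the arylacetaldehyde, and the sulfonylated indole and the methoxyarene are not oxidised by the periodinane.

Step 5
Reactants: 8 1,4-dibromobenzene
Product: 10 1-bromo-4-(3-methylbut-2-enyl)benzene, via 4-bromophenyllithium 9 (not isolated)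
Conditions: n-BuLi (1.0 equiv), THF, −78 °C; CuI (10 mol %), prenyl bromide (1.2 equiv), −78 °C → rt
Reagents that add atoms: 1-bromo-3-methylbut-2-ene (prenyl bromide), CC(C)=CCBr
Why: Mono lithium–bromine exchange followed by copper-mediated allylic substitution; the aryl nucleophile attacks the unhindered primary carbon of prenyl bromide (SN2, α-attack) and not the tertiary γ-carbon, so the linear prenyl arene and not the 1,1-dimethylallyl isomer should form.

Step 6
Reactants: 10 1-bromo-4-(3-methylbut-2-enyl)benzene
Product: 11 [4-(3-methylbut-2-enyl)phenyl]hydrazine
Conditions: N2H4·H2O (4 equiv), KOH (2 equiv), Pd[P(o-tolyl)3]2 (0.5 mol %), CyPF-tBu [(R)-1-[(SP)-2-(dicyclohexylphosphino)ferrocenyl]ethyldi-tert-butylphosphine, 0.5 mol %], 1,4-dioxane, 100 °C, Ar; extractive work-up under Ar, used at once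
Reagents that add atoms: hydrazine hydrate, NN.O
Why: Buchwald–Hartwig-type C–N coupling of an aryl bromide with hydrazine; the bulky bisphosphine favours monoarylation, and the basic, non-oxidising medium should leave the trisubstituted alkene untouched.

Step 7
Reactants: 7 2-[2,3,5,6-tetramethoxy-4-(1-tosylindol-3-yl)phenyl]acetaldehyde; 11 [4-(3-methylbut-2-enyl)phenyl]hydrazine
Product: 13 3-[2,3,5,6-tetramethoxy-4-(1-tosylindol-3-yl)phenyl]-5-(3-methylbut-2-enyl)indole, via arylhydrazone 12 (not isolated)
Conditions: 11 (1.2 equiv), degassed AcOH, rt, 1 h, then 90 °C, Ar
Reagents that add atoms: none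
Why: Condensation of 11 with 7 at room temperature gives the N-arylhydrazone 12, so that no free aldehyde should remain when the mixture is heated; acetic acid then tautomerises 12 to the ene-hydrazine through its only enolisable carbon, the benzylic CH2. The N-protonated ene-hydrazine undergoes the [3,3]-sigmatropic (diaza-Cope) shift, which breaks the N–N bond and joins the former α-carbon to an ortho carbon of the hydrazine ring (C3–C3a). Rearomatisation gives an ortho-aminoaryl iminium ion, the aniline nitrogen adds to the iminium carbon in a 5-exo-trig closure (N1–C2) that forms the pyrrole ring, and loss of ammonia from the aminal aromatises it. The closest known reaction type is the Fischer indole synthesis of 3-arylindoles from arylacetaldehyde arylhydrazones in acetic acid. No stereocentre is formed. Regioselectivity is secured by the substrate: the hydrazine is para-substituted, so its two ortho carbons are equivalent and the prenyl group must end on C5, and the aldehyde has one α-carbon, so the aryl group must end on C3 with C2 unsubstituted. Chemoselectivity rests on the weakness of the acid, which should not protonate the trisubstituted alkene, and on the sulfonyl group, which removes the nucleophilicity of indole B toward the aldehyde and the iminium intermediates.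

Step 8
Reactants: 13 3-[2,3,5,6-tetramethoxy-4-(1-tosylindol-3-yl)phenyl]-5-(3-methylbut-2-enyl)indole
Product: 14 3-[4-(indol-3-yl)-2,3,5,6-tetramethoxyphenyl]-5-(3-methylbut-2-enyl)indole
Conditions: KOH (10 equiv), MeOH/THF (2:1), 65 °C
Reagents that add atoms: none
Why: Base-mediated desulfonylation; hydroxide or methoxide attacks sulfur and expels the indolide, a good leaving group, while the methyl ethers, the free indole A and the isolated trisubstituted alkene are inert to these conditions.

## Compound list

1 | 1,2,4,5-tetramethoxybenzene | COc1cc(OC)c(OC)cc1OC | starting material
2 | 1,4-dibromo-2,3,5,6-tetramethoxybenzene | COc1c(Br)c(OC)c(OC)c(Br)c1OC | intermediate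
3 | (4-bromo-2,3,5,6-tetramethoxyphenyl)lithium (formed in the flask, not isolated) | [Li]c1c(OC)c(OC)c(Br)c(OC)c1OC | intermediate
4 | 2-(4-bromo-2,3,5,6-tetramethoxyphenyl)ethanol | OCCc1c(OC)c(OC)c(Br)c(OC)c1OC | intermediate
5 | (1-tosylindol-3-yl)boronic acid [1-(4-methylphenylsulfonyl)indol-3-ylboronic acid] | Cc1ccc(cc1)S(=O)(=O)n1cc(B(O)O)c2ccccc12 | starting material
6 | 2-[2,3,5,6-tetramethoxy-4-(1-tosylindol-3-yl)phenyl]ethanol | OCCc1c(OC)c(OC)c(-c2cn(S(=O)(=O)c3ccc(C)cc3)c3ccccc23)c(OC)c1OC | intermediate
7 | 2-[2,3,5,6-tetramethoxy-4-(1-tosylindol-3-yl)phenyl]acetaldehyde | O=CCc1c(OC)c(OC)c(-c2cn(S(=O)(=O)c3ccc(C)cc3)c3ccccc23)c(OC)c1OC | intermediate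
8 | 1,4-dibromobenzene | Brc1ccc(Br)cc1 | starting material
9 | (4-bromophenyl)lithium (formed in the flask, not isolated) | [Li]c1ccc(Br)cc1 | intermediate
10 | 1-bromo-4-(3-methylbut-2-enyl)benzene | CC(C)=CCc1ccc(Br)cc1 | intermediate
11 | [4-(3-methylbut-2-enyl)phenyl]hydrazine | NNc1ccc(CC=C(C)C)cc1 | intermediate
12 | N-[4-(3-methylbut-2-enyl)phenyl]hydrazone of 7 (E isomer drawn, geometry immaterial; formed in the flask, not isolated) | CC(C)=CCc1ccc(N/N=C/Cc2c(OC)c(OC)c(-c3cn(S(=O)(=O)c4ccc(C)cc4)c4ccccc34)c(OC)c2OC)cc1 | intermediate
13 | 3-[2,3,5,6-tetramethoxy-4-(1-tosylindol-3-yl)phenyl]-5-(3-methylbut-2-enyl)indole | COc1c(OC)c(-c2c[nH]c3ccc(CC=C(C)C)cc23)c(OC)c(OC)c1-c1cn(S(=O)(=O)c2ccc(C)cc2)c2ccccc12 | intermediate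
14 | 3-[4-(indol-3-yl)-2,3,5,6-tetramethoxyphenyl]-5-(3-methylbut-2-enyl)indole (CNP0306547.0) | COc1c(OC)c(-c2c[nH]c3ccc(CC=C(C)C)cc23)c(OC)c(OC)c1-c1c[nH]c2ccccc12 | target

## Step count and risk assessment

Total step count: 8 (steps 1–4 to 7, steps 5–6 to 11, then steps 7 and 8). Longest linear sequence: 6 steps (1 → 2 → 4 → 6 → 7 → 13 → 14).

Least certain steps:

Step 7 (key step). The most likely failure is a rearrangement that is too slow at a temperature and acidity the prenyl group tolerates. Raising the acid strength would then invite Markovnikov addition of acid to the trisubstituted alkene. Two further risks are acid- or air-induced degradation of the electron-rich hydrazone before the [3,3] shift (N–N cleavage to the aniline) and condensation of the free C2 of the new indole with aldehyde that has not yet been converted into 12. Fallback: setting out from 7, the indolization would be run with commercial 4-bromophenylhydrazine hydrochloride (AcOH, 100 °C, or EtOH/H2SO4), a partner with nothing acid-labile, to give 5-bromo-3-[2,3,5,6-tetramethoxy-4-(1-tosylindol-3-yl)phenyl]indole F1. The prenyl group would then be introduced last by an α-selective Suzuki–Miyaura coupling of F1 with 3-methylbut-2-enylboronic acid pinacol ester. The catalyst would be the bulky carbene complex of divalent palladium PdCl2(IPent)(3-chloropyridine) [IPent = 1,3-bis(2,6-di(pentan-3-yl)phenyl)imidazol-2-ylidene], with aqueous KOH in THF at 65 °C. The route is rejoined at 13; should the base also cleave the sulfonamide, this only anticipates step 8.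

Step 6. The likely problems are over-arylation to diarylhydrazines, hydrodebromination through a palladium hydride derived from bound hydrazine, migration of the prenyl double bond into conjugation with the ring at 100 °C in base, and air oxidation of the free hydrazine during isolation. Fallback: setting out from 10, lithium–bromine exchange (n-BuLi, THF, −78 °C) would give [4-(3-methylbut-2-enyl)phenyl]lithium F2. Electrophilic amination of F2 with di-tert-butyl azodicarboxylate would give di-tert-butyl 1-[4-(3-methylbut-2-enyl)phenyl]hydrazine-1,2-dicarboxylate F3. Both carbamates would then be removed without protic acid (TMSOTf, 2,6-lutidine, CH2Cl2, 0 °C, then MeOH), rejoining the route at 11.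

Step 3. Protodeboronation of the heteroaryl boronic acid may outrun oxidative addition into the hindered, electron-rich C–Br bond, and reduction of the C–Br bond is a further possibility. Fallback, with reversed polarity and a different order of bond formation: setting out from 2, the aryllithium 3 would be transmetalated with ZnCl2 to (4-bromo-2,3,5,6-tetramethoxyphenyl)zinc chloride F4. Negishi coupling of F4 (Pd2(dba)3/SPhos, THF, 50 °C) with 3-iodo-1-tosylindole F5 (from indole with I2/KOH in DMF, then NaH/TsCl) would give 3-(4-bromo-2,3,5,6-tetramethoxyphenyl)-1-tosylindole F6. Suzuki–Miyaura coupling of F6 with the robust (E)-2-ethoxyvinylboronic acid pinacol ester (Pd(OAc)2/SPhos, K3PO4, dioxane/H2O, 100 °C) would give 3-[4-[(E)-2-ethoxyvinyl]-2,3,5,6-tetramethoxyphenyl]-1-tosylindole F7. Hydrolysis of the enol ether (aqueous HCl, THF, rt) would rejoin the route at 7, with no increase in step count.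

Step 2. Opening of the epoxide by the hindered, chelated aryllithium may be sluggish, which would allow competing alkylation by the 1-bromobutane formed in the exchange, or protonation on warming. Fallback: setting out from 2, the aryllithium 3 would instead be allylated (CuI cat., allyl bromide, −78 °C → rt) to 1-allyl-4-bromo-2,3,5,6-tetramethoxybenzene F8. Coupling of F8 with 5 under the conditions of step 3 would give 3-(4-allyl-2,3,5,6-tetramethoxyphenyl)-1-tosylindole F9. Lemieux–Johnson cleavage of the terminal alkene (OsO4 cat., NaIO4, 2,6-lutidine, dioxane/H2O) would rejoin the route at 7.

## Further compounds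

F1 | step 7 | 5-bromo-3-[2,3,5,6-tetramethoxy-4-(1-tosylindol-3-yl)phenyl]indole | COc1c(OC)c(-c2c[nH]c3ccc(Br)cc23)c(OC)c(OC)c1-c1cn(S(=O)(=O)c2ccc(C)cc2)c2ccccc12
F2 | step 6 | [4-(3-methylbut-2-enyl)phenyl]lithium | [Li]c1ccc(CC=C(C)C)cc1
F3 | step 6 | di-tert-butyl 1-[4-(3-methylbut-2-enyl)phenyl]hydrazine-1,2-dicarboxylate | CC(C)=CCc1ccc(N(NC(=O)OC(C)(C)C)C(=O)OC(C)(C)C)cc1
F4 | step 3 | (4-bromo-2,3,5,6-tetramethoxyphenyl)zinc chloride | Cl[Zn]c1c(OC)c(OC)c(Br)c(OC)c1OC
F5 | step 3 | 3-iodo-1-tosylindole | Cc1ccc(S(=O)(=O)n2cc(I)c3ccccc32)cc1
F6 | step 3 | 3-(4-bromo-2,3,5,6-tetramethoxyphenyl)-1-tosylindole | COc1c(OC)c(-c2cn(S(=O)(=O)c3ccc(C)cc3)c3ccccc23)c(OC)c(OC)c1Br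
F7 | step 3 | 3-[4-[(E)-2-ethoxyvinyl]-2,3,5,6-tetramethoxyphenyl]-1-tosylindole | CCO/C=C/c1c(OC)c(OC)c(-c2cn(S(=O)(=O)c3ccc(C)cc3)c3ccccc23)c(OC)c1OC
F8 | step 2 | 1-allyl-4-bromo-2,3,5,6-tetramethoxybenzene | C=CCc1c(OC)c(OC)c(Br)c(OC)c1OC
F9 | step 2 | 3-(4-allyl-2,3,5,6-tetramethoxyphenyl)-1-tosylindole | C=CCc1c(OC)c(OC)c(-c2cn(S(=O)(=O)c3ccc(C)cc3)c3ccccc23)c(OC)c1OC
A1 | alternative 1 | 2,5-dihydroxy-3-(1-SEM-indol-3-yl)-6-(5-prenyl-1-SEM-indol-3-yl)-1,4-benzoquinone | O=C1C(O)=C(c2cn(COCC[Si](C)(C)C)c3ccccc23)C(=O)C(O)=C1c1cn(COCC[Si](C)(C)C)c2ccc(CC=C(C)C)cc12
A2 | alternative 1 | 1-(1-SEM-indol-3-yl)-4-(5-prenyl-1-SEM-indol-3-yl)butane-2,3-dione | O=C(Cc1cn(COCC[Si](C)(C)C)c2ccccc12)C(=O)Cc1cn(COCC[Si](C)(C)C)c2ccc(CC=C(C)C)cc12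
A3 | alternative 2 | 2,5-dihydroxy-3-(indol-3-yl)-6-(5-prenylindol-3-yl)-1,4-benzoquinone | O=C1C(O)=C(c2c[nH]c3ccccc23)C(=O)C(O)=C1c1c[nH]c2ccc(CC=C(C)C)cc12
A4 | alternative 2 | S-ethyl 3-(indol-3-yl)-2-oxopropanethioate | CCSC(=O)C(=O)Cc1c[nH]c2ccccc12
A5 | alternative 2 | S-ethyl 3-(5-prenylindol-3-yl)-2-oxopropanethioate | CCSC(=O)C(=O)Cc1c[nH]c2ccc(CC=C(C)C)cc12
A6 | alternative 3 | 3-[4-(indol-3-yl)-2,3,5,6-tetramethoxyphenyl]-5-prenyl-1-SEM-indole | COc1c(OC)c(-c2c[nH]c3ccccc23)c(OC)c(OC)c1-c1cn(COCC[Si](C)(C)C)c2ccc(CC=C(C)C)cc12
A7 | alternative 3 | 3-[2,3,5,6-tetramethoxy-4-(5-prenyl-1-SEM-indol-3-yl)phenyl]-2H-azirine | COc1c(OC)c(C2=NC2)c(OC)c(OC)c1-c1cn(COCC[Si](C)(C)C)c2ccc(CC=C(C)C)cc12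
A8 | alternative 3 | 2-(trimethylsilyl)phenyl trifluoromethanesulfonate | C[Si](C)(C)c1ccccc1OS(=O)(=O)C(F)(F)F
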